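## The problem

The target (26) is a trans-fused bicyclo[5.3.0]decane of the daucane type: a cyclopentane (C1–C5) shares the C1–C5 bond with a cycloheptenone (C5–C10 and C1). The numbering used throughout is: C1 the methyl-bearing ring-fusion carbon, C2 and C3 the ring methylenes, C4 the carbon carrying the isopropyl group and the 4-hydroxybenzoate, C5 the ring-fusion CH, C6 the carbinol, C7=C8(CH3) the alkene, C9 the ketone and C10 the methylene between C9 and C1. Four contiguous stereocentres must be set: quaternary C1 (R), the fully substituted C4 (R), C5 (S) and C6 (S). The C1 methyl and the C4 oxygen lie on one face, and H5 and the C6 hydroxyl on the other, so the ring fusion is trans. C1 has no neighbour from which it could be derived and needs an enantioselective reagent. Once set, C1 can direct C5, and C5 can direct both C6 (through an aldol) and C4 (1,2-induction in an addition to a C4 ketone). The fragile parts are the tertiary aryl ester, the γ-hydroxy enone and the free phenol. The ester is hard to form beside the isopropyl group, ionises in strong acid, and sits 1,3 to a secondary hydroxyl that could take over the acyl group under base. Base can also isomerise the γ-hydroxy enone to a 1,4-dione. Because a secondary hydroxyl is acylated far more easily than a tertiary one, the C6 oxygen must be masked before the ester is made and freed last without base. The feature that opens the synthesis is that C1, C5 and C6 lie β, α and one bond beyond α to a carbonyl placed at C4, so a 3-substituted cyclopent-2-enone can accept the methyl group at C1 and its enolate can accept C6. The C7=C8–C9=O unit is then the retron of an aldol condensation between a C9 ethyl ketone and a C7 aldehyde.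

## Retrosynthesis

**26 ⇒ 25 ⇒ 22 (C7=C8).** The final operation only frees the C6 hydroxyl of silyl ether 25. The seven-membered ring of 25 is cut at the C7=C8 double bond, which leads to keto aldehyde 22. This cut is preferred to C8–C9 or C1–C10 because the enone is an aldol-condensation retron and the bond touches no stereocentre. What remains is a cyclopentane with two arms. The forward reaction must enolise the C9 ketone toward C8 and leave C6 untouched. The trans disposition of the arms helps, since closure from C10 or from C6 would give a strained trans-fused bicyclo[3.3.0]octane. The methanolic base is expected to remove the aryl silyl group of 22, so 25 is written with the free phenol.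

**22 ⇒ 21 ⇒ 19 (carbonyl unmasking).** No skeletal bond is cut. The C7 aldehyde is traced to the dimethyl acetal (21) and the C9 ketone to a 1,1-disubstituted alkene (19). The masks keep every enolisable carbonyl out of the molecule while organometallic reagents and a strong base are used. The forward steps are an ozonolysis that must spare the benzoate ring and the acetal C–H, and an acetal hydrolysis mild enough for a secondary silyl ether and a tertiary ester.

**19 ⇒ 14 + 18 (C4 O–acyl bond).** The ester is disconnected to tertiary alcohol 14 and acid chloride 18, which comes in two steps from 4-hydroxybenzoic acid (15) through acid 17. Acylating at this early stage, rather than on the bicyclic enone, allows the alkoxide method, which a ketone or enone would not tolerate. The forward reaction must acylate a crowded alkoxide without moving the neighbouring silyl group.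

**14 ⇒ 13 ⇒ 12 (C4–isopropyl bond).** Cutting the C4–CH(CH3)2 bond gives cyclopentanone 13, the silyl ether of aldol 12. The isopropyl group is chosen as the nucleophile, rather than the ring carbons, because the adjacent C5 side chain can then steer it to the opposite face. The forward addition must beat enolisation and reduction, which calls for an organocerium reagent.

**12 ⇒ 8 + 9 + 10 (C1–CH3 and C5–C6).** Aldol 12 is split into enone 8, trimethylaluminium (9) and 2,2-dimethoxyacetaldehyde (10). This is the strongest simplification of the route: three stereocentres and twelve of the fifteen skeletal carbons disappear into an achiral enone and two commercial reagents. The alternative of adding the C10 arm to 3-methylcyclopentenone would need a functionalised nucleophile; methyl transfer from aluminium under copper catalysis is the better-precedented quaternary-centre synthesis. The forward step must control the enantioface at C1, the enolate face at C5 and the anti aldol geometry at C6.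

**8 ⇒ 4 + 5; 4 ⇒ 2 ⇒ 1 (C1–C10).** Enone 8 is cut at the ring–arm bond into 3-ethoxycyclopent-2-en-1-one (5) and the Grignard reagent 6 of allylic chloride 4. Chloride 4 comes from alcohol 2 via mesylate 3, and 2 from 2-ethylacrolein (1). The allyl unit is symmetric, so allylic transposition cannot give an isomer. The only demand is a gentle acidic work-up, so that the exocyclic alkene of carbinol 7 and enone 8 does not move into conjugation.

## Roads not taken

**Alternative 1:** The cut is at C1–C5 and C6–C7 together. The precursor is alkynyl siloxyvinylcyclopropane A1, in which a terminal alkyne (C5≡C6) hangs from the C4 carbinol and a three-carbon tether leads to the methyl-bearing alkene carbon C1. With [Rh(CO)2Cl]2 (monovalent rhodium), A1 would undergo an intramolecular [5+2] cycloaddition with opening of the cyclopropane C7–C9 bond to give bicyclic diene A2. Both rings form in one step, which the chosen plan cannot match: its key step closes no ring and a separate aldol closure is needed. The C9 oxygen also arrives in place. The weak points for this target are three. The alkene terminus that must become quaternary C1 is 1,1-disubstituted, the least reactive class of partner. C1 has to be relayed from C4 across the tether, and C4 itself is a tertiary propargylic carbinol between an isopropyl group and a chain, which is hard to make as one enantiomer. After the cycloaddition the functionality is misplaced: C5=C6 needs a face-selective hydroboration and the enol ether at C9=C10 must be converted into a C7=C8 enone, with an endo/exo regiochemical question at C8. Against the better ring economy of A2, the chosen plan offers a catalytic enantioselective start from an achiral enone, three contiguous centres in one operation, and an oxidation pattern that needs no transposition.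

**Alternative 2:** The cut is at C7–C8 and C1–C10. Diene A3 (a 1-methyl-2-vinylcyclopentene with C4 as a dioxolane) and siloxyvinyl diazoacetate A4 would be combined with Rh2(S-PTAD)4 (dirhodium tetrakis[(S)-N-phthaloyl-1-adamantylglycinate], divalent rhodium). Cyclopropanation of the vinyl group and Cope rearrangement of the cis-divinylcyclopropane would give cycloheptadiene A5. This sets C1 by catalyst control and closes the seven-membered ring in the same step, which is at least as good as the chosen key step for C1 and better for ring formation. Its difficulties lie elsewhere. The Cope step must engage a tetrasubstituted cyclopentene carbon. C8 arrives as a methyl ester that has to be reduced to a methyl group beside a β-keto ester unit. C5=C6 must still be turned into H5 and the C6 hydroxyl. The C4 ketone, once unmasked, is conjugated and would take the isopropyl group under control only from the remote C1. The chosen plan has no carbon at the wrong oxidation level and sets C4 and C6 from the adjacent C5.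

**Alternative 3:** The cut is at C8–C9. Phenyl selenoester A6, a fully substituted cyclopentane carrying a propenyl ketone at C5, would be treated with Bu3SnH and AIBN. The acyl radical at C9 adds 7-endo to the β-carbon C8 and gives trans-fused dione A7. The ring closure is irreversible, neutral and free of the enolisation-regiochemistry question that the chosen aldol closure has to answer; in that respect it is the better closure. However, A6 already contains C1, C4 and C5, so the stereochemical problem is moved, not solved, and would still need a sequence like the chosen key step. A7 then has two ketones to tell apart: C6 must be reduced to one carbinol epimer, unsaturation must be introduced at C7=C8 toward C9 only, and C5, now α to a ketone, can epimerise to the cis-fused series. Stoichiometric tin and selenium add to the cost. The chosen plan never passes through a C6 ketone: C6 is made as the carbinol with its configuration in the key step, and the closure gives the enone directly.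

Key step: step 4

Assumption: the sense of induction of phosphoramidite L (6-{bis[(1S)-1-(naphthalen-2-yl)ethyl]amino}dibenzo[d,f][1,3,2]dioxaphosphepine or its enantiomer) on enone 8 is inferred from related 3-substituted cyclopentenones; the enantiomer that gives (R)-configured C1 is the one used.

Assumption: commercial 10 is an aqueous solution and is extracted, dried and distilled to the anhydrous monomer directly before use; this is handling of a starting material and is not counted as a step.

## Route

Step 1
Reactants: 1 2-methylidenebutanal (2-ethylacrolein)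
Product: 2 2-methylidenebutan-1-ol
Conditions: NaBH4, CeCl3·7H2O, MeOH, 0 °C
Reagents that add atoms: none
Why: Luche reduction; the cerium-modified borohydride delivers hydride 1,2 to the enal, so the allylic alcohol forms without saturation of the alkene; no stereocentre is involved.

Step 2
Reactants: 2 2-methylidenebutan-1-ol
Product: 4 2-(chloromethyl)but-1-ene, via 2-methylidenebutyl methanesulfonate 3 (not isolated)
Conditions: MsCl, LiCl, 2,4,6-collidine, DMF, 0 °C to rt
Reagents that add atoms: lithium chloride, [Li+].[Cl-]
Why: Mesylation of the primary allylic alcohol and chloride displacement in the same flask; direct and allylic (SN2′) displacement give the same product because both termini are CH2, and the buffered medium keeps acid away from the 1,1-disubstituted alkene.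

Step 3
Reactants: 4 2-(chloromethyl)but-1-ene; 5 3-ethoxycyclopent-2-en-1-one
Product: 8 3-(2-methylidenebutyl)cyclopent-2-en-1-one, via (2-methylidenebutyl)magnesium chloride 6 (not isolated), via 3-ethoxy-1-(2-methylidenebutyl)cyclopent-2-en-1-ol 7 (not isolated)
Conditions: Mg, THF, 0 °C; 5, THF, 0 °C; 1 M HCl, 0 °C
Reagents that add atoms: none
Why: Stork–Danheiser enone synthesis; the allylic Grignard reagent adds 1,2 to the vinylogous ester and cold dilute acid hydrolyses the enol ether with loss of the tertiary hydroxyl, which transposes the carbonyl; slow addition of 4 to excess magnesium limits Wurtz coupling, and the brief cold acid treatment keeps the exocyclic alkene out of conjugation.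

Step 4
Reactants: 8 3-(2-methylidenebutyl)cyclopent-2-en-1-one; 9 trimethylaluminium; 10 2,2-dimethoxyacetaldehyde
Product: 12 (2S,3R)-2-[(1R)-1-hydroxy-2,2-dimethoxyethyl]-3-methyl-3-(2-methylidenebutyl)cyclopentan-1-one, via dimethylaluminium (3R)-3-methyl-3-(2-methylidenebutyl)cyclopent-1-en-1-olate 11 (not isolated)
Conditions: CuTC (copper thiophene-2-carboxylate, 5 mol %), phosphoramidite L (10 mol %), Me3Al, Et2O, −30 °C; MeLi, THF, −78 °C; 10, −78 °C; aq. potassium sodium tartrate, cold
Reagents that add atoms: none
Why: This is a copper-catalysed asymmetric conjugate addition of a trialkylaluminium to a 3-substituted cyclopentenone with aldol trapping of the enolate, a known three-component reaction type. Me3Al activates the enone as a Lewis acid and passes a methyl group to the copper–phosphoramidite complex; the methylcopper species adds to C1 through a π-complex and a trivalent copper intermediate, and reductive elimination forms the C1–CH3 bond and the aluminium enolate 11 regiospecifically across C4–C5. MeLi converts 11 into the more nucleophilic lithium aluminate, which adds through C5 to aldehyde 10 in a closed six-membered chair transition state and forms the C5–C6 bond. No ring is closed. C1 is set by the ligand, which selects one face of the planar enone. C5 is set by C1, because the aldehyde approaches the enolate face that carries the methyl group, anti to the larger branched 2-methylidenebutyl arm. C6 is set by the enolate geometry, fixed as E by the ring, so the chair with the dimethoxymethyl group equatorial gives the anti aldol. The step needs 1,4- over 1,2-methyl transfer (secured by copper catalysis at low temperature) and aldol addition faster than methyl transfer to the aldehyde or retro-aldol (aldehyde added last at −78 °C, cold quench).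

Step 5
Reactants: 12 (2S,3R)-2-[(1R)-1-hydroxy-2,2-dimethoxyethyl]-3-methyl-3-(2-methylidenebutyl)cyclopentan-1-one
Product: 13 (2S,3R)-2-[(1R)-1-{[tert-butyl(dimethyl)silyl]oxy}-2,2-dimethoxyethyl]-3-methyl-3-(2-methylidenebutyl)cyclopentan-1-one
Conditions: TBSOTf, 2,6-lutidine, CH2Cl2, −78 °C
Reagents that add atoms: tert-butyldimethylsilyl trifluoromethanesulfonate, CC(C)(C)[Si](C)(C)OS(=O)(=O)C(F)(F)F
Why: Silylation of a hindered aldol hydroxyl with the silyl triflate is fast at −78 °C, where retro-aldol, β-elimination and activation of the dimethyl acetal do not compete; the ether blocks C6 for the later acylation at C4.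

Step 6
Reactants: 13 (2S,3R)-2-[(1R)-1-{[tert-butyl(dimethyl)silyl]oxy}-2,2-dimethoxyethyl]-3-methyl-3-(2-methylidenebutyl)cyclopentan-1-one
Product: 14 (1R,2S,3R)-2-[(1R)-1-{[tert-butyl(dimethyl)silyl]oxy}-2,2-dimethoxyethyl]-3-methyl-3-(2-methylidenebutyl)-1-(propan-2-yl)cyclopentan-1-ol
Conditions: i-PrMgCl, CeCl3 (anhydrous), THF, −78 to 0 °C; aq. NH4Cl
Reagents that add atoms: isopropylmagnesium chloride, CC(C)[Mg]Cl
Why: Organocerium addition to a hindered, enolisable ketone; the weakly basic isopropylcerium reagent adds where the Grignard reagent alone would enolise C5 or reduce the carbonyl. Attack from the face of H5, anti to the bulky C5 side chain (1,2-induction), places the new hydroxyl cis to that chain and sets C4 as R.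

Step 7
Reactants: 15 4-hydroxybenzoic acid
Product: 17 4-{[tert-butyl(dimethyl)silyl]oxy}benzoic acid, via tert-butyl(dimethyl)silyl 4-{[tert-butyl(dimethyl)silyl]oxy}benzoate 16 (not isolated)
Conditions: TBSCl, imidazole, DMF, rt; AcOH/THF/H2O, rt
Reagents that add atoms: tert-butyldimethylsilyl chloride, CC(C)(C)[Si](C)(C)Cl
Why: Both acidic hydrogens are silylated and the much more labile silyl ester is then hydrolysed selectively by aqueous acetic acid, conditions to which aryl silyl ethers are stable.

Step 8
Reactants: 17 4-{[tert-butyl(dimethyl)silyl]oxy}benzoic acid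
Product: 18 4-{[tert-butyl(dimethyl)silyl]oxy}benzoyl chloride
Conditions: (COCl)2, DMF (cat.), CH2Cl2, 0 °C to rt
Reagents that add atoms: oxalyl chloride, ClC(=O)C(=O)Cl
Why: Acid chloride formation through the chloroiminium species formed from DMF; the by-products are gases and the aryl silyl ether tolerates the anhydrous conditions.

Step 9
Reactants: 14 (1R,2S,3R)-2-[(1R)-1-{[tert-butyl(dimethyl)silyl]oxy}-2,2-dimethoxyethyl]-3-methyl-3-(2-methylidenebutyl)-1-(propan-2-yl)cyclopentan-1-ol; 18 4-{[tert-butyl(dimethyl)silyl]oxy}benzoyl chloride
Product: 19 (1R,2S,3R)-2-[(1R)-1-{[tert-butyl(dimethyl)silyl]oxy}-2,2-dimethoxyethyl]-3-methyl-3-(2-methylidenebutyl)-1-(propan-2-yl)cyclopentyl 4-{[tert-butyl(dimethyl)silyl]oxy}benzoate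
Conditions: n-BuLi, THF, −78 °C; 18, −78 to 0 °C
Reagents that add atoms: none
Why: Acylation of a tertiary lithium alkoxide with an aroyl chloride, the standard esterification of tertiary alcohols; no enolisable carbonyl is present, the C6 oxygen is blocked, and the lithium counter-ion and low temperature hold back silyl migration. The C4–O bond is not broken, so C4 is retained.

Step 10
Reactants: 19 (1R,2S,3R)-2-[(1R)-1-{[tert-butyl(dimethyl)silyl]oxy}-2,2-dimethoxyethyl]-3-methyl-3-(2-methylidenebutyl)-1-(propan-2-yl)cyclopentyl 4-{[tert-butyl(dimethyl)silyl]oxy}benzoate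
Product: 21 (1R,2S,3R)-2-[(1R)-1-{[tert-butyl(dimethyl)silyl]oxy}-2,2-dimethoxyethyl]-3-methyl-3-(2-oxobutyl)-1-(propan-2-yl)cyclopentyl 4-{[tert-butyl(dimethyl)silyl]oxy}benzoate, via secondary ozonide (3-ethyl-1,2,4-trioxolane) 20 (not isolated)
Conditions: O3, CH2Cl2, −78 °C (Sudan red 7B end point); PPh3, −78 °C to rt
Reagents that add atoms: ozone, [O-][O+]=O
Why: Ozonolysis of the 1,1-disubstituted alkene (cycloaddition, cycloreversion, recombination to the ozonide) and reduction with PPh3 gives the ethyl ketone; the alkene reacts far faster than the benzoate ring or the acetal C–H, and the indicator dye marks the end point.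

Step 11
Reactants: 21 (1R,2S,3R)-2-[(1R)-1-{[tert-butyl(dimethyl)silyl]oxy}-2,2-dimethoxyethyl]-3-methyl-3-(2-oxobutyl)-1-(propan-2-yl)cyclopentyl 4-{[tert-butyl(dimethyl)silyl]oxy}benzoate
Product: 22 (1R,2S,3R)-2-[(1R)-1-{[tert-butyl(dimethyl)silyl]oxy}-2-oxoethyl]-3-methyl-3-(2-oxobutyl)-1-(propan-2-yl)cyclopentyl 4-{[tert-butyl(dimethyl)silyl]oxy}benzoate
Conditions: TsOH·H2O (cat.), acetone/H2O, rt
Reagents that add atoms: water, O
Why: Acid-catalysed hydrolysis of the dimethyl acetal; catalytic sulfonic acid in wet acetone at room temperature stays below what cleaves a hindered secondary silyl ether, an aryl silyl ether or a tertiary benzoate, and does not enolise C6.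

Step 12
Reactants: 22 (1R,2S,3R)-2-[(1R)-1-{[tert-butyl(dimethyl)silyl]oxy}-2-oxoethyl]-3-methyl-3-(2-oxobutyl)-1-(propan-2-yl)cyclopentyl 4-{[tert-butyl(dimethyl)silyl]oxy}benzoate
Product: 25 (1R,3aR,8S,8aS)-8-{[tert-butyl(dimethyl)silyl]oxy}-3a,6-dimethyl-5-oxo-1-(propan-2-yl)-1,2,3,3a,4,5,8,8a-octahydroazulen-1-yl 4-hydroxybenzoate, via phenol keto aldehyde 23 (not isolated), via β-hydroxy ketone 24 (not isolated)
Conditions: K2CO3, MeOH, rt to 45 °C; aq. NH4Cl
Reagents that add atoms: none
Why: Intramolecular aldol condensation; methoxide first removes the aryl silyl group (the phenoxide then shields the ester from methanolysis), the C9 ketone enolises toward C8 and adds to the C7 aldehyde (7-enolendo-exo-trig), and E1cB loss of water gives the conjugated enone. Closure from C10 or C6 would give a strained trans-fused bicyclo[3.3.0]octane and is reversible; C7 and C8 end as sp2 carbons, so no new stereocentre remains.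

Step 13
Reactants: 25 (1R,3aR,8S,8aS)-8-{[tert-butyl(dimethyl)silyl]oxy}-3a,6-dimethyl-5-oxo-1-(propan-2-yl)-1,2,3,3a,4,5,8,8a-octahydroazulen-1-yl 4-hydroxybenzoate
Product: 26 (1R,3aR,8S,8aS)-8-hydroxy-3a,6-dimethyl-5-oxo-1-(propan-2-yl)-1,2,3,3a,4,5,8,8a-octahydroazulen-1-yl 4-hydroxybenzoate
Conditions: HF·pyridine, pyridine, THF, 0 °C to rt
Reagents that add atoms: none
Why: Fluoride cleavage of the secondary silyl ether in a weakly acidic buffered medium, which avoids base-induced acyl migration from the C4 oxygen to the C6 oxygen and isomerisation of the γ-hydroxy enone; the C6–O bond is not broken, so all four stereocentres are retained.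

## Compound list

1 | 2-methylidenebutanal (2-ethylacrolein) | CCC(=C)C=O | starting material
2 | 2-methylidenebutan-1-ol | CCC(=C)CO | intermediate
3 | 2-methylidenebutyl methanesulfonate | CCC(=C)COS(C)(=O)=O | intermediate
4 | 2-(chloromethyl)but-1-ene | CCC(=C)CCl | intermediate
5 | 3-ethoxycyclopent-2-en-1-one | CCOC1=CC(=O)CC1 | starting material
6 | (2-methylidenebutyl)magnesium chloride | CCC(=C)C[Mg]Cl | intermediate
7 | 3-ethoxy-1-(2-methylidenebutyl)cyclopent-2-en-1-ol (racemic; present as its chloromagnesium alkoxide until acid is added) | CCOC1=CC(O)(CC(=C)CC)CC1 | intermediate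
8 | 3-(2-methylidenebutyl)cyclopent-2-en-1-one | O=C1C=C(CC(=C)CC)CC1 | intermediate
9 | trimethylaluminium | C[Al](C)C | starting material
10 | 2,2-dimethoxyacetaldehyde | O=CC(OC)OC | starting material
11 | dimethylaluminium (3R)-3-methyl-3-(2-methylidenebutyl)cyclopent-1-en-1-olate | C[Al](C)OC1=C[C@@](C)(CC(=C)CC)CC1 | intermediate
12 | (2S,3R)-2-[(1R)-1-hydroxy-2,2-dimethoxyethyl]-3-methyl-3-(2-methylidenebutyl)cyclopentan-1-one | O=C1CC[C@](C)(CC(=C)CC)[C@H]1[C@@H](O)C(OC)OC | intermediate
13 | (2S,3R)-2-[(1R)-1-{[tert-butyl(dimethyl)silyl]oxy}-2,2-dimethoxyethyl]-3-methyl-3-(2-methylidenebutyl)cyclopentan-1-one | O=C1CC[C@](C)(CC(=C)CC)[C@H]1[C@@H](O[Si](C)(C)C(C)(C)C)C(OC)OC | intermediate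
14 | (1R,2S,3R)-2-[(1R)-1-{[tert-butyl(dimethyl)silyl]oxy}-2,2-dimethoxyethyl]-3-methyl-3-(2-methylidenebutyl)-1-(propan-2-yl)cyclopentan-1-ol | COC(OC)[C@H](O[Si](C)(C)C(C)(C)C)[C@@H]1[C@](C)(CC[C@@]1(O)C(C)C)CC(=C)CC | intermediate
15 | 4-hydroxybenzoic acid | OC(=O)c1ccc(O)cc1 | starting material
16 | tert-butyl(dimethyl)silyl 4-{[tert-butyl(dimethyl)silyl]oxy}benzoate | CC(C)(C)[Si](C)(C)OC(=O)c1ccc(O[Si](C)(C)C(C)(C)C)cc1 | intermediate
17 | 4-{[tert-butyl(dimethyl)silyl]oxy}benzoic acid | OC(=O)c1ccc(O[Si](C)(C)C(C)(C)C)cc1 | intermediate
18 | 4-{[tert-butyl(dimethyl)silyl]oxy}benzoyl chloride | ClC(=O)c1ccc(O[Si](C)(C)C(C)(C)C)cc1 | intermediate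
19 | (1R,2S,3R)-2-[(1R)-1-{[tert-butyl(dimethyl)silyl]oxy}-2,2-dimethoxyethyl]-3-methyl-3-(2-methylidenebutyl)-1-(propan-2-yl)cyclopentyl 4-{[tert-butyl(dimethyl)silyl]oxy}benzoate | COC(OC)[C@H](O[Si](C)(C)C(C)(C)C)[C@@H]1[C@](C)(CC[C@@]1(OC(=O)c2ccc(O[Si](C)(C)C(C)(C)C)cc2)C(C)C)CC(=C)CC | intermediate
20 | secondary ozonide of 19: (1R,2S,3R)-2-[(1R)-1-{[tert-butyl(dimethyl)silyl]oxy}-2,2-dimethoxyethyl]-3-[(3-ethyl-1,2,4-trioxolan-3-yl)methyl]-3-methyl-1-(propan-2-yl)cyclopentyl 4-{[tert-butyl(dimethyl)silyl]oxy}benzoate (trioxolane carbon as a mixture) | COC(OC)[C@H](O[Si](C)(C)C(C)(C)C)[C@@H]1[C@](C)(CC[C@@]1(OC(=O)c2ccc(O[Si](C)(C)C(C)(C)C)cc2)C(C)C)CC3(CC)OCOO3 | intermediate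
21 | (1R,2S,3R)-2-[(1R)-1-{[tert-butyl(dimethyl)silyl]oxy}-2,2-dimethoxyethyl]-3-methyl-3-(2-oxobutyl)-1-(propan-2-yl)cyclopentyl 4-{[tert-butyl(dimethyl)silyl]oxy}benzoate | COC(OC)[C@H](O[Si](C)(C)C(C)(C)C)[C@@H]1[C@](C)(CC[C@@]1(OC(=O)c2ccc(O[Si](C)(C)C(C)(C)C)cc2)C(C)C)CC(=O)CC | intermediate
22 | (1R,2S,3R)-2-[(1R)-1-{[tert-butyl(dimethyl)silyl]oxy}-2-oxoethyl]-3-methyl-3-(2-oxobutyl)-1-(propan-2-yl)cyclopentyl 4-{[tert-butyl(dimethyl)silyl]oxy}benzoate | O=C[C@H](O[Si](C)(C)C(C)(C)C)[C@@H]1[C@](C)(CC[C@@]1(OC(=O)c2ccc(O[Si](C)(C)C(C)(C)C)cc2)C(C)C)CC(=O)CC | intermediate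
23 | (1R,2S,3R)-2-[(1R)-1-{[tert-butyl(dimethyl)silyl]oxy}-2-oxoethyl]-3-methyl-3-(2-oxobutyl)-1-(propan-2-yl)cyclopentyl 4-hydroxybenzoate (phenol keto aldehyde) | O=C[C@H](O[Si](C)(C)C(C)(C)C)[C@@H]1[C@](C)(CC[C@@]1(OC(=O)c2ccc(O)cc2)C(C)C)CC(=O)CC | intermediate
24 | 8-{[tert-butyl(dimethyl)silyl]oxy}-7-hydroxy-3a,6-dimethyl-5-oxo-1-(propan-2-yl)decahydroazulen-1-yl 4-hydroxybenzoate (β-hydroxy ketone; the two new centres at the hydroxyl- and methyl-bearing carbons undefined, the other four as in 22) | CC1C(O)[C@H](O[Si](C)(C)C(C)(C)C)[C@@H]2[C@](C)(CC[C@@]2(OC(=O)c3ccc(O)cc3)C(C)C)CC1=O | intermediate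
25 | (1R,3aR,8S,8aS)-8-{[tert-butyl(dimethyl)silyl]oxy}-3a,6-dimethyl-5-oxo-1-(propan-2-yl)-1,2,3,3a,4,5,8,8a-octahydroazulen-1-yl 4-hydroxybenzoate | CC1=C[C@H](O[Si](C)(C)C(C)(C)C)[C@@H]2[C@](C)(CC[C@@]2(OC(=O)c3ccc(O)cc3)C(C)C)CC1=O | intermediate
26 | (1R,3aR,8S,8aS)-8-hydroxy-3a,6-dimethyl-5-oxo-1-(propan-2-yl)-1,2,3,3a,4,5,8,8a-octahydroazulen-1-yl 4-hydroxybenzoate (CNP0153637.1) | CC1=C[C@H](O)[C@@H]2[C@](C)(CC[C@@]2(OC(=O)c2ccc(O)cc2)C(C)C)CC1=O | target

## Step count and least certain steps

Total: 13 steps. Longest linear sequence: 11 steps (steps 1–6 and 9–13, from 2-ethylacrolein); steps 7 and 8 are the two-step side branch to acid chloride 18.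

**Step 4 (key step).** The most likely failure is poor facial selectivity at C5, because the enolate distinguishes only a methyl group from a CH2-linked arm on the neighbouring quaternary carbon. Further risks are methyl transfer from aluminium to the aldehyde in place of the aldol, retro-aldol on warming, and lower enantioselectivity on a five-membered enone than on six-membered ones. The fallback separates the two bond formations. It sets out from 8: the same copper-catalysed methyl addition is quenched with TMSCl and the enolate is isolated as trimethyl{[(3R)-3-methyl-3-(2-methylidenebutyl)cyclopent-1-en-1-yl]oxy}silane F1. F1 is then cleaved with MeLi to the amine-free lithium enolate, transmetalated with ZnCl2 to the zinc enolate and combined with 10 at −78 °C, which returns to the route at 12. This removes aluminium and copper residues from the aldol, allows the enolate metal to be chosen for a tighter closed transition state, and gives a purification point before the aldol.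

**Step 9.** The crowded tertiary alkoxide may acylate slowly, and during that time the silyl group may migrate from the C6 oxygen to the C4 oxygen, so that the acyl group ends on C6. The fallback avoids any alkoxide. It sets out from 14 and acid 17: 17 is converted with 2,4,6-trichlorobenzoyl chloride and Et3N into the mixed anhydride 4-{[tert-butyl(dimethyl)silyl]oxy}benzoic 2,4,6-trichlorobenzoic anhydride F2, which acylates 14 under DMAP in hot toluene (Yamaguchi esterification) and returns to the route at 19.

**Step 12 (with step 11 before it).** The free α-silyloxy aldehyde 22 may epimerise at C6 through its enol before the ring closes, the reaction may stop at the β-hydroxy ketone, and the base may deconjugate the γ-silyloxy enone; in step 11, partial loss of the secondary silyl ether or ionisation of the tertiary ester is possible. The fallback never frees the aldehyde. It sets out from 21: kinetic deprotonation on the ethyl side with LiN(iPr)2 and TMSCl at −78 °C gives the trimethylsilyl enol ether of 21 (C8=C9) F3. TMSOTf in CH2Cl2 at −78 °C closes the ring by an intramolecular Mukaiyama aldol reaction onto the dimethyl acetal and gives the bicyclic β-methoxy ketone F4. DBU eliminates methanol to give the bis-silylated enone F5, and HF·pyridine removes both silyl groups, which returns to the route at 26.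

**Step 6.** Enolisation of C5 with expulsion of the β-silyloxy group, reduction by β-hydride transfer from the isopropyl reagent, and insufficient facial selectivity (the face anti to the C5 chain also carries the C1 arm) are the risks. The fallback changes the order of protection and addition. It sets out from 12: the unprotected aldol is treated with excess i-PrMgCl/CeCl3, so that the C6 alkoxide forms first; an alkoxide is not a leaving group and disfavours enolisation next to it. This gives the diol (1R,2S,3R)-2-[(1R)-1-hydroxy-2,2-dimethoxyethyl]-3-methyl-3-(2-methylidenebutyl)-1-(propan-2-yl)cyclopentan-1-ol F6. Selective silylation of its secondary hydroxyl (TBSOTf, 2,6-lutidine, −78 °C) returns to the route at 14.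

## Further compounds

F1 | step 4 | trimethyl{[(3R)-3-methyl-3-(2-methylidenebutyl)cyclopent-1-en-1-yl]oxy}silane | C[Si](C)(C)OC1=C[C@@](C)(CC(=C)CC)CC1
F2 | step 9 | 4-{[tert-butyl(dimethyl)silyl]oxy}benzoic 2,4,6-trichlorobenzoic anhydride | CC(C)(C)[Si](C)(C)Oc1ccc(cc1)C(=O)OC(=O)c1c(Cl)cc(Cl)cc1Cl
F3 | step 12 | trimethylsilyl enol ether of 21 (C8=C9): (1R,2S,3R)-2-[(1R)-1-{[tert-butyl(dimethyl)silyl]oxy}-2,2-dimethoxyethyl]-3-methyl-1-(propan-2-yl)-3-[2-(trimethylsilyloxy)but-2-en-1-yl]cyclopentyl 4-{[tert-butyl(dimethyl)silyl]oxy}benzoate | COC(OC)[C@H](O[Si](C)(C)C(C)(C)C)[C@@H]1[C@](C)(CC[C@@]1(OC(=O)c2ccc(O[Si](C)(C)C(C)(C)C)cc2)C(C)C)CC(O[Si](C)(C)C)=CC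
F4 | step 12 | 8-{[tert-butyl(dimethyl)silyl]oxy}-7-methoxy-3a,6-dimethyl-5-oxo-1-(propan-2-yl)decahydroazulen-1-yl 4-{[tert-butyl(dimethyl)silyl]oxy}benzoate (methoxy- and methyl-bearing carbons undefined) | CC1C(OC)[C@H](O[Si](C)(C)C(C)(C)C)[C@@H]2[C@](C)(CC[C@@]2(OC(=O)c3ccc(O[Si](C)(C)C(C)(C)C)cc3)C(C)C)CC1=O
F5 | step 12 | (1R,3aR,8S,8aS)-8-{[tert-butyl(dimethyl)silyl]oxy}-3a,6-dimethyl-5-oxo-1-(propan-2-yl)-1,2,3,3a,4,5,8,8a-octahydroazulen-1-yl 4-{[tert-butyl(dimethyl)silyl]oxy}benzoate | CC1=C[C@H](O[Si](C)(C)C(C)(C)C)[C@@H]2[C@](C)(CC[C@@]2(OC(=O)c3ccc(O[Si](C)(C)C(C)(C)C)cc3)C(C)C)CC1=O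
F6 | step 6 | (1R,2S,3R)-2-[(1R)-1-hydroxy-2,2-dimethoxyethyl]-3-methyl-3-(2-methylidenebutyl)-1-(propan-2-yl)cyclopentan-1-ol | COC(OC)[C@H](O)[C@@H]1[C@](C)(CC[C@@]1(O)C(C)C)CC(=C)CC
A1 | alternative 1 | tert-butyl({1-[5-ethynyl-2,6-dimethyl-5-(triethylsilyloxy)hept-1-en-1-yl]-2-methylcyclopropyl}oxy)dimethylsilane (C4 configured as in the SMILES; alkene and cyclopropane geometry open) | C#C[C@](O[Si](CC)(CC)CC)(C(C)C)CCC(C)=CC1(O[Si](C)(C)C(C)(C)C)CC1C
A2 | alternative 1 | tert-butyl{[3a,6-dimethyl-1-(propan-2-yl)-1-(triethylsilyloxy)-1,2,3,3a,6,7-hexahydroazulen-5-yl]oxy}dimethylsilane (configuration as in the SMILES) | C[C@@H]1CC=C2[C@](O[Si](CC)(CC)CC)(C(C)C)CC[C@]2(C)C=C1O[Si](C)(C)C(C)(C)C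
A3 | alternative 2 | 6-ethenyl-7-methyl-1,4-dioxaspiro[4.4]non-6-ene | C=CC1=C(C)CCC12OCCO2
A4 | alternative 2 | methyl 3-{[tert-butyl(dimethyl)silyl]oxy}-2-diazobut-3-enoate | COC(=O)C(=[N+]=[N-])C(=C)O[Si](C)(C)C(C)(C)C
A5 | alternative 2 | methyl 5-{[tert-butyl(dimethyl)silyl]oxy}-3a-methyl-2,3,4,7-tetrahydro-3aH-spiro[azulene-1,2'-[1,3]dioxolane]-6-carboxylate (configuration as in the SMILES) | COC(=O)C1=C(O[Si](C)(C)C(C)(C)C)C[C@@]2(C)CCC3(OCCO3)C2=CC1
A6 | alternative 3 | Se-phenyl 2-{2-[(2E)-but-2-enoyl]-1-methyl-3-(propan-2-yl)-3-(triethylsilyloxy)cyclopentyl}ethaneselenoate (configuration as in the SMILES) | C/C=C/C(=O)[C@@H]1[C@](C)(CC[C@@]1(O[Si](CC)(CC)CC)C(C)C)CC(=O)[Se]c1ccccc1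
A7 | alternative 3 | 3a,6-dimethyl-1-(propan-2-yl)-1-(triethylsilyloxy)octahydroazulene-5,8-dione (trans-fused; methyl-bearing ring carbon as a mixture) | CC1CC(=O)[C@@H]2[C@](C)(CC[C@@]2(O[Si](CC)(CC)CC)C(C)C)CC1=O
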